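**Retrosynthetic overview**

1. Target 28 ⇐ global methanolysis of its tris-TBS/triacetate 27.
2. 27 ⇐ one-flask double ring formation from acyclic 1,3-diketone 15 and chalcone 22: first the pyranone (cyclodehydration to dienyl flavone 24, never isolated), then the cyclohexene by an exo-selective VANOL–borate Diels–Alder that sets all three stereocentres.
3. 15 ⇐ C-prenylation ⇐ C-acylation of dienyl acetophenone 7 with acid chloride 13; 7 ⇐ Suzuki coupling of iodide 3 (from phloroacetophenone).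
4. 22 ⇐ selective acetylation of morachalcone A 21 ⇐ Claisen–Schmidt condensation of 3-prenylresacetophenone 17 with aldehyde 19.
5. Ring order: the three benzene rings are bought; pyranone, then cyclohexene, both in step 12.

The route is written for the VANOL enantiomer whose spiro-borate shields the Cα-Si face of the chelated chalcone so the diene adds to the Cα-Re/Cβ-Re face.

**Step 1**
Reactants: 1 2,4,6-trihydroxyacetophenone
Product: 2 1-[2-hydroxy-4,6-bis(tert-butyldimethylsilyloxy)phenyl]ethanone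
Conditions: TBSCl (2.1 equiv), imidazole, DMF, 0 °C → rt
Reagents that add atoms: tert-butyldimethylsilyl chloride, CC(C)(C)[Si](C)(C)Cl
Why: Chelation-controlled O-silylation; the para OH and one of the two equivalent ortho OH groups react, and the remaining ortho OH is locked in a hydrogen bond to the ketone and stays free.

**Step 2**
Reactants: 2 1-[2-hydroxy-4,6-bis(tert-butyldimethylsilyloxy)phenyl]ethanone
Product: 3 1-[2-hydroxy-3-iodo-4,6-bis(tert-butyldimethylsilyloxy)phenyl]ethanone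
Conditions: NIS (1.05 equiv), CH2Cl2, 0 °C, dark
Reagents that add atoms: N-iodosuccinimide, O=C1CCC(=O)N1I
Why: Electrophilic aromatic iodination directed ortho to the free phenol; the alternative position lies between two bulky OTBS groups and is blocked.

**Step 3**
Reactants: 3 1-[2-hydroxy-3-iodo-4,6-bis(tert-butyldimethylsilyloxy)phenyl]ethanone, 4 2-methylbut-1-en-3-yne, 5 pinacolborane
Product: 7 1-[2-hydroxy-3-[(E)-3-methylbuta-1,3-dienyl]-4,6-bis(tert-butyldimethylsilyloxy)phenyl]ethanone, via dienyl pinacol boronate 6 (not isolated)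
Conditions: 4, 5, Cp2Zr(H)Cl (5 mol%), Et3N (10 mol%), neat, 40 °C; then 3, Pd(OAc)2/SPhos (cat.), K3PO4, THF/H2O, 45 °C
Reagents that add atoms: none
Why: Zirconium-catalysed syn-hydroboration of the terminal alkyne gives the (E)-dienyl boronate, and Suzuki–Miyaura coupling with retention installs the (E)-diene on the hindered aryl iodide.

**Step 4**
Reactants: 8 methyl 2,4-dihydroxybenzoate, 9 prenyl bromide (1-bromo-3-methylbut-2-ene)
Product: 11 2-hydroxy-4-(3-methylbut-2-enyloxy)benzoic acid, via methyl 2-hydroxy-4-prenyloxybenzoate 10 (not isolated)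
Conditions: K2CO3, DMF, rt; then LiOH, MeOH/H2O, 50 °C; cold dilute HCl
Reagents that add atoms: lithium hydroxide, [Li+].[OH-]
Why: Williamson etherification occurs only at the 4-OH because the 2-OH is hydrogen-bonded to the ester, and saponification in the same pot gives the acid.

**Step 5**
Reactants: 11 2-hydroxy-4-(3-methylbut-2-enyloxy)benzoic acid
Product: 13 2-(tert-butyldimethylsilyloxy)-4-(3-methylbut-2-enyloxy)benzoyl chloride, via bis-TBS benzoate 12 (not isolated)
Conditions: TBSCl (2.2 equiv), imidazole, CH2Cl2, rt, filter; then (COCl)2, DMF (cat.), CH2Cl2, 0 °C → rt; high vacuum, used crude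
Reagents that add atoms: tert-butyldimethylsilyl chloride, CC(C)(C)[Si](C)(C)Cl; oxalyl chloride, O=C(Cl)C(Cl)=O
Why: Silylation of both OH groups followed by Vilsmeier-type conversion of the silyl ester into the acid chloride under neutral conditions, which spares the aryl silyl ether and the prenyl ether.

**Step 6**
Reactants: 7 1-[2-hydroxy-3-[(E)-3-methylbuta-1,3-dienyl]-4,6-bis(tert-butyldimethylsilyloxy)phenyl]ethanone, 13 2-(tert-butyldimethylsilyloxy)-4-(3-methylbut-2-enyloxy)benzoyl chloride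
Product: 14 1-[2-hydroxy-3-[(E)-3-methylbuta-1,3-dienyl]-4,6-bis(tert-butyldimethylsilyloxy)phenyl]-3-[2-(tert-butyldimethylsilyloxy)-4-(3-methylbut-2-enyloxy)phenyl]propane-1,3-dione
Conditions: LiHMDS (3.2 equiv), THF, −78 °C; then 13, −78 → −20 °C; aq. NH4Cl
Reagents that add atoms: none
Why: Claisen-type C-acylation of the phenoxide/enolate dianion (one-pot equivalent of the Baker–Venkataraman rearrangement) gives the 1,3-diketone directly, and low temperature keeps the silyl ethers intact.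

**Step 7**
Reactants: 14 the 1,3-dione from step 6, 9 prenyl bromide
Product: 15 1-[2-hydroxy-3-[(E)-3-methylbuta-1,3-dienyl]-4,6-bis(tert-butyldimethylsilyloxy)phenyl]-2-(3-methylbut-2-enyl)-3-[2-(tert-butyldimethylsilyloxy)-4-(3-methylbut-2-enyloxy)phenyl]propane-1,3-dione
Conditions: K2CO3, acetone, rt → 40 °C
Reagents that add atoms: none
Why: C-alkylation of the β-diketone at the doubly activated carbon (the chelated phenol is far less nucleophilic); the new α-stereocentre is racemic and is erased in step 12, and 15 is handled as the open diketone in equilibrium with its hemiketal.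

**Step 8**
Reactants: 16 2,4-dihydroxyacetophenone, 9 prenyl bromide
Product: 17 1-[2,4-dihydroxy-3-(3-methylbut-2-enyl)phenyl]ethanone
Conditions: 10% aq. KOH, 0 °C → rt; chromatography
Reagents that add atoms: none
Why: Nuclear C-prenylation of the ambident resorcinolate in water, where C3 between the two oxygens is the most nucleophilic carbon; the 5-C- and O-prenyl isomers are separated.

**Step 9**
Reactants: 18 2,4-dihydroxybenzaldehyde
Product: 19 2,4-bis(methoxymethoxy)benzaldehyde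
Conditions: MOMCl (2.5 equiv), iPr2NEt, CH2Cl2, 0 °C → rt
Reagents that add atoms: chloromethyl methyl ether, COCCl
Why: Acetal protection of both phenols so that the aldehyde stays electrophilic under the strongly basic condensation.

**Step 10**
Reactants: 17 1-[2,4-dihydroxy-3-(3-methylbut-2-enyl)phenyl]ethanone, 19 2,4-bis(methoxymethoxy)benzaldehyde
Product: 21 morachalcone A, (E)-1-[2,4-dihydroxy-3-(3-methylbut-2-enyl)phenyl]-3-(2,4-dihydroxyphenyl)prop-2-en-1-one, via bis-MOM chalcone 20 (not isolated)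
Conditions: 50% aq. KOH, EtOH, rt, 48 h; then 3 M HCl, MeOH, 50 °C, 1 h
Reagents that add atoms: none
Why: Claisen–Schmidt condensation gives the thermodynamic (E)-enone by E1cB dehydration, and brief acid methanolysis of the MOM acetals in the same pot frees the phenols.

**Step 11**
Reactants: 21 morachalcone A
Product: 22 morachalcone A 2,4,4'-triacetate, 4-[(E)-3-[4-acetoxy-2-hydroxy-3-(3-methylbut-2-enyl)phenyl]-3-oxoprop-1-enyl]-1,3-phenylene diacetate
Conditions: Ac2O (3.2 equiv), pyridine, CH2Cl2, 0 °C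
Reagents that add atoms: acetic anhydride, CC(=O)OC(C)=O
Why: Chelation-controlled acetylation; the 2'-OH is hydrogen-bonded to the ketone and flanked by the prenyl group, so it stays free as the boron-binding site, and the acetates make the enone a better dienophile.

**Step 12**
Reactants: 15 the 2-prenyl-1,3-dione from step 7, 22 morachalcone A 2,4,4'-triacetate, 23 VANOL (enantiomer chosen for the 1S,5R,6S configuration of 27)
Product: 27 tris-TBS triacetate of the target, 8-[(1S,5R,6S)-cyclohexenyl] adduct, via dienyl flavone 24 (not isolated), via chalcone VANOL borate 25 (not isolated), via adduct VANOL borate 26 (not isolated)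
Conditions: (i) 15, AcOH, PhCF3, 4 Å MS, 60 °C, then evaporate; (ii) 23, BH3·THF, AcOH, THF, rt, then 22; (iii) combine (i) and (ii), PhCF3, 4 Å MS, rt → 40 °C; H2O work-up; SiO2 separation of exo from endo
Reagents that add atoms: none
Why: Acid-catalysed cyclodehydration through the only free phenol closes the pyranone regiospecifically to the labile 8-dienyl flavone 24, which is consumed at once in a chiral spiro-borate-mediated asymmetric Diels–Alder reaction of the 2'-hydroxychalcone; suprafacial addition keeps the chalcone trans geometry (C5/C6 trans), the exo transition state places the flavone and aroyl groups trans (C1/C6), and the ligand directs the diene to the Cα-Re/Cβ-Re face, giving (1S,5R,6S).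

**Step 13**
Reactants: 27 tris-TBS triacetate of the target
Product: 28 target, 8-[(1S,5R,6S)-6-[2,4-dihydroxy-3-(3-methylbut-2-enyl)benzoyl]-5-(2,4-dihydroxyphenyl)-3-methylcyclohex-2-en-1-yl]-5,7-dihydroxy-2-[2-hydroxy-4-(3-methylbut-2-enyloxy)phenyl]-3-(3-methylbut-2-enyl)chromen-4-one
Conditions: K2CO3, degassed MeOH/THF, 0 °C → rt; AcOH quench
Reagents that add atoms: none
Why: Mild base methanolysis removes the three aryl acetates and three aryl silyl ethers without acid, so the prenyl groups and the adduct survive; the only epimerisable centre (α to the ketone) is already in the thermodynamic all-trans arrangement.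

**Compound list**

1 | 2,4,6-trihydroxyacetophenone | CC(=O)c1c(O)cc(O)cc1O | starting material
2 | 1-[2-hydroxy-4,6-bis(tert-butyldimethylsilyloxy)phenyl]ethanone | CC(=O)c1c(O)cc(O[Si](C)(C)C(C)(C)C)cc1O[Si](C)(C)C(C)(C)C | intermediate
3 | 1-[2-hydroxy-3-iodo-4,6-bis(tert-butyldimethylsilyloxy)phenyl]ethanone | CC(=O)c1c(O)c(I)c(O[Si](C)(C)C(C)(C)C)cc1O[Si](C)(C)C(C)(C)C | intermediate
4 | 2-methylbut-1-en-3-yne | C=C(C)C#C | starting material
5 | pinacolborane | CC1(C)OBOC1(C)C | starting material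
6 | (E)-4,4,5,5-tetramethyl-2-(3-methylbuta-1,3-dienyl)-1,3,2-dioxaborolane | C=C(C)/C=C/B1OC(C)(C)C(C)(C)O1 | intermediate
7 | 1-[2-hydroxy-3-[(E)-3-methylbuta-1,3-dienyl]-4,6-bis(tert-butyldimethylsilyloxy)phenyl]ethanone | CC(=O)c1c(O)c(/C=C/C(C)=C)c(O[Si](C)(C)C(C)(C)C)cc1O[Si](C)(C)C(C)(C)C | intermediate
8 | methyl 2,4-dihydroxybenzoate | COC(=O)c1ccc(O)cc1O | starting material
9 | prenyl bromide (1-bromo-3-methylbut-2-ene) | CC(C)=CCBr | starting material
10 | methyl 2-hydroxy-4-(3-methylbut-2-enyloxy)benzoate | COC(=O)c1ccc(OCC=C(C)C)cc1O | intermediate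
11 | 2-hydroxy-4-(3-methylbut-2-enyloxy)benzoic acid | OC(=O)c1ccc(OCC=C(C)C)cc1O | intermediate
12 | tert-butyldimethylsilyl 2-(tert-butyldimethylsilyloxy)-4-(3-methylbut-2-enyloxy)benzoate | CC(C)=CCOc1ccc(C(=O)O[Si](C)(C)C(C)(C)C)c(O[Si](C)(C)C(C)(C)C)c1 | intermediate
13 | 2-(tert-butyldimethylsilyloxy)-4-(3-methylbut-2-enyloxy)benzoyl chloride | CC(C)=CCOc1ccc(C(Cl)=O)c(O[Si](C)(C)C(C)(C)C)c1 | intermediate
14 | 1-[2-hydroxy-3-[(E)-3-methylbuta-1,3-dienyl]-4,6-bis(TBS-oxy)phenyl]-3-[2-(TBS-oxy)-4-(3-methylbut-2-enyloxy)phenyl]propane-1,3-dione | CC(C)=CCOc1ccc(C(=O)CC(=O)c2c(O)c(/C=C/C(C)=C)c(O[Si](C)(C)C(C)(C)C)cc2O[Si](C)(C)C(C)(C)C)c(O[Si](C)(C)C(C)(C)C)c1 | intermediate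
15 | 2-(3-methylbut-2-enyl) derivative of 14 (racemic at C2; ring–chain tautomer of the 2-hydroxyflavanone) | CC(C)=CCOc1ccc(C(=O)C(CC=C(C)C)C(=O)c2c(O)c(/C=C/C(C)=C)c(O[Si](C)(C)C(C)(C)C)cc2O[Si](C)(C)C(C)(C)C)c(O[Si](C)(C)C(C)(C)C)c1 | intermediate
16 | 2,4-dihydroxyacetophenone | CC(=O)c1ccc(O)cc1O | starting material
17 | 1-[2,4-dihydroxy-3-(3-methylbut-2-enyl)phenyl]ethanone | CC(=O)c1ccc(O)c(CC=C(C)C)c1O | intermediate
18 | 2,4-dihydroxybenzaldehyde | O=Cc1ccc(O)cc1O | starting material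
19 | 2,4-bis(methoxymethoxy)benzaldehyde | COCOc1ccc(C=O)c(OCOC)c1 | intermediate
20 | (E)-1-[2,4-dihydroxy-3-(3-methylbut-2-enyl)phenyl]-3-[2,4-bis(methoxymethoxy)phenyl]prop-2-en-1-one | COCOc1ccc(/C=C/C(=O)c2ccc(O)c(CC=C(C)C)c2O)c(OCOC)c1 | intermediate
21 | morachalcone A | O=C(/C=C/c1ccc(O)cc1O)c1ccc(O)c(CC=C(C)C)c1O | intermediate
22 | morachalcone A 2,4,4'-triacetate (2'-OH free) | CC(=O)Oc1ccc(/C=C/C(=O)c2ccc(OC(C)=O)c(CC=C(C)C)c2O)c(OC(C)=O)c1 | intermediate
23 | VANOL, 3,3'-diphenyl-2,2'-binaphthalene-1,1'-diol (axial chirality not expressible in SMILES; recovered) | Oc1c(-c2c(-c3ccccc3)cc3ccccc3c2O)c(-c2ccccc2)cc2ccccc12 | starting material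
24 | 5,7-bis(TBS-oxy)-2-[2-(TBS-oxy)-4-(3-methylbut-2-enyloxy)phenyl]-8-[(E)-3-methylbuta-1,3-dienyl]-3-(3-methylbut-2-enyl)chromen-4-one | CC(C)=CCOc1ccc(-c2oc3c(/C=C/C(C)=C)c(O[Si](C)(C)C(C)(C)C)cc(O[Si](C)(C)C(C)(C)C)c3c(=O)c2CC=C(C)C)c(O[Si](C)(C)C(C)(C)C)c1 | intermediate
25 | spiro-borate of 22 (2'-phenoxide and C=O on boron) with VANOL (axis not encoded) | CC(=O)Oc1ccc(/C=C/C2=[O+][B-]3(Oc4c(-c5c(-c6ccccc6)cc6ccccc6c5O3)c(-c3ccccc3)cc3ccccc43)Oc3c(CC=C(C)C)c(OC(C)=O)ccc32)c(OC(C)=O)c1 | intermediate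
26 | VANOL spiro-borate of adduct 27 (axis not encoded) | CC(C)=CCOc1ccc(-c2oc3c([C@H]4C=C(C)C[C@@H](c5ccc(OC(C)=O)cc5OC(C)=O)[C@@H]4C6=[O+][B-]7(Oc8c(-c9c(-c%10ccccc%10)cc%10ccccc%10c9O7)c(-c7ccccc7)cc7ccccc87)Oc7c(CC=C(C)C)c(OC(C)=O)ccc76)c(O[Si](C)(C)C(C)(C)C)cc(O[Si](C)(C)C(C)(C)C)c3c(=O)c2CC=C(C)C)c(O[Si](C)(C)C(C)(C)C)c1 | intermediate
27 | 8-[(1S,5R,6S)-6-[4-acetoxy-2-hydroxy-3-(3-methylbut-2-enyl)benzoyl]-5-(2,4-diacetoxyphenyl)-3-methylcyclohex-2-en-1-yl]-5,7-bis(TBS-oxy)-2-[2-(TBS-oxy)-4-(3-methylbut-2-enyloxy)phenyl]-3-(3-methylbut-2-enyl)chromen-4-one | CC(C)=CCOc1ccc(-c2oc3c([C@H]4C=C(C)C[C@@H](c5ccc(OC(C)=O)cc5OC(C)=O)[C@@H]4C(=O)c4ccc(OC(C)=O)c(CC=C(C)C)c4O)c(O[Si](C)(C)C(C)(C)C)cc(O[Si](C)(C)C(C)(C)C)c3c(=O)c2CC=C(C)C)c(O[Si](C)(C)C(C)(C)C)c1 | intermediate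
28 | 8-[(1S,5R,6S)-6-[2,4-dihydroxy-3-(3-methylbut-2-enyl)benzoyl]-5-(2,4-dihydroxyphenyl)-3-methylcyclohex-2-en-1-yl]-5,7-dihydroxy-2-[2-hydroxy-4-(3-methylbut-2-enyloxy)phenyl]-3-(3-methylbut-2-enyl)chromen-4-one | CC(C)=CCOc1ccc(-c2oc3c([C@H]4C=C(C)C[C@@H](c5ccc(O)cc5O)[C@@H]4C(=O)c4ccc(O)c(CC=C(C)C)c4O)c(O)cc(O)c3c(=O)c2CC=C(C)C)c(O)c1 | target

**Totals**

Total step count: 13. Longest linear sequence: 7 steps (1, 2, 3, 6, 7, 12, 13).

**Three steps most likely to fail**

Step 12. The acetic acid may be too weak to dehydrate 15 cleanly, or the diene may suffer under acid. The exo:endo ratio in this class of borate Diels–Alder reactions is often only about 1:1 to 2:1. The fallback takes the acid step away from the diene and isolates the diene before the cycloaddition. It sets out from iodide 3. Acylation with 13 (LiHMDS, THF, −78 °C) gives 1-[2-hydroxy-3-iodo-4,6-bis(TBS-oxy)phenyl]-3-[2-(TBS-oxy)-4-(3-methylbut-2-enyloxy)phenyl]propane-1,3-dione F1. C-prenylation with 9 (K2CO3, acetone) gives its 2-(3-methylbut-2-enyl) derivative F2. Cyclodehydration with catalytic CSA in toluene at 60 °C, with no diene present, gives 8-iodo-5,7-bis(TBS-oxy)-2-[2-(TBS-oxy)-4-(3-methylbut-2-enyloxy)phenyl]-3-(3-methylbut-2-enyl)chromen-4-one F3. Suzuki–Miyaura coupling of F3 with boronate 6 comes back to the route at 24, now purified, which enters the borate Diels–Alder with 22 to give 27. Ligand and endo/exo tuning can then be done on clean material.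

Step 3. The aryl iodide carries two ortho substituents, and the silyl ether ortho to the ketone may not survive aqueous phosphate. The fallback replaces the boron coupling by a Heck reaction and elimination. From 3, Heck coupling with 2-methylbut-3-en-2-ol (Pd(OAc)2, P(o-tol)3, Et3N, MeCN, 70 °C) gives 1-[2-hydroxy-3-[(E)-3-hydroxy-3-methylbut-1-enyl]-4,6-bis(TBS-oxy)phenyl]ethanone F4. Dehydration of the tertiary allylic alcohol with Burgess reagent (THF, rt) comes back to the route at 7.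

Step 8. Direct C-prenylation gives the 3-isomer in only modest yield beside 5-C- and O-prenyl products. The fallback fixes the position by halogenation and cross-coupling. From 16, iodination (I2, HIO3, aq. EtOH) between the two hydroxyl groups gives 1-(2,4-dihydroxy-3-iodophenyl)ethanone F5. Stille coupling with tributyl(3-methylbut-2-enyl)stannane (Pd(PPh3)4, DMF, 90 °C), which transfers the linear prenyl group, comes back to the route at 17.

**Further compounds**

F1 | step 12 | 1-[2-hydroxy-3-iodo-4,6-bis(TBS-oxy)phenyl]-3-[2-(TBS-oxy)-4-(3-methylbut-2-enyloxy)phenyl]propane-1,3-dione | CC(C)=CCOc1ccc(C(=O)CC(=O)c2c(O)c(I)c(O[Si](C)(C)C(C)(C)C)cc2O[Si](C)(C)C(C)(C)C)c(O[Si](C)(C)C(C)(C)C)c1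
F2 | step 12 | 2-(3-methylbut-2-enyl) derivative of F1 (racemic) | CC(C)=CCOc1ccc(C(=O)C(CC=C(C)C)C(=O)c2c(O)c(I)c(O[Si](C)(C)C(C)(C)C)cc2O[Si](C)(C)C(C)(C)C)c(O[Si](C)(C)C(C)(C)C)c1
F3 | step 12 | 8-iodo-5,7-bis(TBS-oxy)-2-[2-(TBS-oxy)-4-(3-methylbut-2-enyloxy)phenyl]-3-(3-methylbut-2-enyl)chromen-4-one | CC(C)=CCOc1ccc(-c2oc3c(I)c(O[Si](C)(C)C(C)(C)C)cc(O[Si](C)(C)C(C)(C)C)c3c(=O)c2CC=C(C)C)c(O[Si](C)(C)C(C)(C)C)c1
F4 | step 3 | 1-[2-hydroxy-3-[(E)-3-hydroxy-3-methylbut-1-enyl]-4,6-bis(TBS-oxy)phenyl]ethanone | CC(=O)c1c(O)c(/C=C/C(C)(C)O)c(O[Si](C)(C)C(C)(C)C)cc1O[Si](C)(C)C(C)(C)C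
F5 | step 8 | 1-(2,4-dihydroxy-3-iodophenyl)ethanone | CC(=O)c1ccc(O)c(I)c1O
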